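Complex with one exchanged is wanted from two flasks, eta and epsilon, which share a temperature but differ in charges and time.

| flask | starting complex | incoming ligand | leaving ligand | temperature | remark | time |
|---|---|---|---|---|---|---|
| Wednesday's | 0.39 M | 0.637 M | 2.45 M | 20 °C | run made earlier |  |
| Saturday's | 0.65 M | 0.637 M | 2.45 M | 35 °C | run made earlier |  |
| Tuesday's | 0.49 M | 0.637 M | 1.7 M | 20 °C | run made earlier |  |
| eta | 0.30 M | 0.637 M | 1.20 M | 35 °C |  | 25 h |
| epsilon | 0.49 M | 0.637 M | 2.45 M | 35 °C |  | 15 h |

| run | time / h | complex with one exchanged / % | starting complex / % |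
|---|---|---|---|
| Wednesday's | 2.00 | 22.1 | 63.4 |
| Wednesday's | 3.00 | 23.0 | 54.2 |
| Wednesday's | 5.00 | 21.2 | 44.6 |
| Wednesday's | 8.00 | 18.3 | 38.7 |
| Wednesday's | 12.0 | 17.6 | 33.5 |
| Wednesday's | 20.0 | 17.3 | 32.0 |
| Saturday's | 0.667 | 19.8 | 67.4 |
| Saturday's | 2.00 | 13.8 | 60.8 |
| Saturday's | 4.00 | 13.6 | 59.5 |
| Saturday's | 6.00 | 13.1 | 60.4 |
| Saturday's | 8.00 | 13.3 | 60.5 |
| Saturday's | 10.0 | 12.1 | 60.8 |
| Tuesday's | 2.00 | 22.8 | 63.8 |
| Tuesday's | 3.00 | 23.4 | 56.2 |
| Tuesday's | 6.00 | 21.9 | 44.7 |
| Tuesday's | 12.0 | 18.5 | 39.2 |
| Tuesday's | 20.0 | 17.1 | 37.4 |

(standard deviation of a reading: 0.5 percentage points)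

- what was read earlier has a scatter of 0.5 percentage points, one standard deviation

1. the winner by amount of complex with one exchanged, in percent of the starting complex charged; "neither" if no more than 2 percentage points parts them (eta / epsilon / neither)
2. how much complex with one exchanged is there at the end, in percent of the starting complex charged: eta
3. how much complex with one exchanged is there at the end, in percent of the starting complex charged: epsilon

With the first exchange alone, starting complex and incoming ligand giving leaving ligand and complex with one exchanged, the two read species would add up to the charge. They do not: at 2.00 h in Wednesday's run they add up to 85.5%. A second exchange, from complex with one exchanged to complex with two exchanged, accounts for the balance and turns the climb into a peak, with Wednesday's readings going from 23.0% to 17.3%.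

Taking the first step minus the second cancels both ligands. So, at one temperature and with both steps in balance, a quotient free of the charges should hold. Saturday's last readings average 13.0% and 60.3%, which leaves 26.7% as complex with two exchanged and gives 0.105. This exchange quotient, c(complex with one exchanged) squared over c(starting complex) times c(complex with two exchanged), is the comproportionation constant. As a check, Wednesday's and Tuesday's last readings, with different charges, give 0.184 and 0.172 at their common lower temperature.

Setting the two outer complexes equal puts the peak at 14.0%, and a ratio of 2 between them still gives 13.3%. Saturday's readings of complex with one exchanged slip from 13.6% to 12.1% against a scatter of 0.5 percentage points, which leaves room for slower processes but does not tell how they act on eta and epsilon. Saturday's readings of starting complex hold near 60.3% from 4.00 h on, and eta and epsilon run longer than that. The reckoning here therefore places both near that flat top, with no gap of 2 points.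

The forecast says neither, with 13.3% for eta and 13.8% for epsilon, since “both runs sit near that flat maximum”.

The flasks give neither: 13.1% in eta and 13.1% in epsilon.

    starting complex + incoming ligand ⇌ leaving ligand + complex with one exchanged (K = 3.40, k = 2.30 L mol⁻¹ h⁻¹, Ea = 78.0 kJ mol⁻¹, ΔH = −55.0 kJ mol⁻¹)
    complex with one exchanged + incoming ligand ⇌ leaving ligand + complex with two exchanged (K = 33.0, k = 3.30 L mol⁻¹ h⁻¹, Ea = 61.0 kJ mol⁻¹, ΔH = −29.0 kJ mol⁻¹)
    incoming ligand → decomposed reagent (k = 0.0180 h⁻¹, Ea = 100 kJ mol⁻¹)
    complex with one exchanged + incoming ligand → over-reaction product (k = 0.0250 L mol⁻¹ h⁻¹, Ea = 79.0 kJ mol⁻¹)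
    (constants at 35 °C)

The exchange quotient stands, at 0.101 in eta and 0.101 in epsilon, but neither flask has come to rest. In a neighbour of eta charged with 1.6 M of incoming ligand, 4.9% starting complex and 85.0% complex with two exchanged give 6.61% through 0.105, and that neighbour holds 6.55%. Over ten times the time, incoming ligand in eta falls from 28% to 6.75% of its charge and starting complex climbs to 73.9%, while the quotient reads 0.0977. Complex with one exchanged is then down to 8.38% in eta at 250 h and 8.14% in epsilon at 150 h.

(The numbers in the tables were computed on assumed constants.)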